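## The problem

Erythribyssin F (34) is an achiral 2-arylbenzofuran-3-carboxylic acid, in effect a coumestan with its lactone open. The benzofuran carries OH at C6 and prenyl at C7, C3 carries the acid, and C2 is bonded to C1' of a phenyl ring with OH at C2' and C4' and prenyl at C5'. There is no stereocentre, so nothing has to be relayed; the only stereochemical element on the way is an E alkene that is consumed when the aryl ring forms. The difficulty is regiochemical and chemoselective. Both prenyl groups sit ortho to phenols, where acid closes them to 2,2-dimethylchromans, and their trisubstituted alkenes are attacked by SeO2, N-halo reagents, free halogen and oxidising palladium conditions, so every step run after a prenyl group is in place must avoid these. Direct prenylation of a resorcinol unit does not separate C5' from C3' (nor C7 from C5), and the two oxygens of the aryl ring must be told apart. The C3 acid and the 2'-OH are one dehydration away from the coumestan lactone, so the end game must be basic or only mildly acidic. The feature that opens a de novo route is the 1,2,4,5-pattern of the aryl ring: oxygen on C2' and C4', hydrogen on C3' and C6', carbon on C1' and C5'. A vinylketene with the benzofuran on its vinyl terminus and prenyl on its α-carbon gives exactly this pattern with an unsubstituted ynol ether.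

## Retrosynthesis

**34 ⇒ 33 ⇒ 32.** The last cuts are the O–CH3 bond of the ester and two O–Si bonds. Silyl on both protected phenols and a methyl ester are preferred to acetal protection because fluoride and then hydroxide finish the synthesis without acid ever meeting a prenylated phenol. Triol ester 33 and bis-silyl ether 32 differ from the target only in protecting groups. The forward steps must stop the hydroxy acid from relactonising on acidification.

**32 ⇒ 23 + 27.** The whole resorcinol ring is taken apart: C5'–C6', C2'–C3', C4'–C5' and C1'–C2' are cut, leading to diazo enone 23 and (triisopropylsilyloxy)acetylene 27. Against a biaryl coupling at C2–C1', this cut needs no prenylated resorcinol building block: the C5' prenyl is already on the diazo carbon and the two oxygens emerge differentiated (free OH from the ketone carbon, silyl ether from the alkyne). Compound 23 is an acyclic chain on a finished benzofuran and 27 has two carbons. The forward reaction must give Wolff migration rather than a hydrogen shift, and one regiochemistry in the ketene–alkyne cycloaddition.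

**23 ⇒ 20 ⇒ 16 + 19, and 19 ⇒ 17 + 3.** The diazo group is removed to enone 20, whose only enolisable position is the α'-methylene. The C=C bond of 20 is cut by olefination into aldehyde 16 and ketophosphonate 19, and 19 into dimethyl (2-oxopropyl)phosphonate 17 and prenyl bromide 3. A phosphonate is preferred to a base-mediated aldol with a methyl ketone because it fixes the site of reaction and the E geometry and needs no hydroxide near the ester and the aryl silyl ether. The prenyl group of C5' is thus attached to an enolate carbon, never to an arene.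

**16 ⇒ 14 ⇒ 13.** The formyl carbon is cut from C2. Oxidising a C2 methyl group (SeO2 or radical bromination) was rejected because both reagents attack the prenyl alkene first. C2–H lies between the ring oxygen and the ester and can be metalated selectively, so 2-unsubstituted ester 14 and its free phenol 13 are the precursors. The forward step needs a base that spares the methyl ester.

**13 ⇒ 12 ⇒ 11 ⇒ 5 + 8, and 8 ⇒ 6.** The furan is opened at O1–C2 and the C3–C3a bond is cut. This leads to aryl β-methoxyacrylate 11, which carries C2, C3 and the ester at the right oxidation level, and from there to arene 5 and vinyl iodide 8, made from methyl 3-methoxyacrylate 6. Compared with routes through an ortho-halophenol, no electrophilic halogen meets the prenyl group, and one acid treatment both closes the furan (through 12) and removes the directing groups. The forward sequence asks for ring lithiation of 5 next to an acetal oxygen and a cross-coupling that keeps the ester.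

**5 ⇒ 2 + 3, and 2 ⇒ 1.** The C7 prenyl is cut from the carbon between the two oxygens of resorcinol bis(methoxymethyl) ether 2, made from resorcinol 1. Lithiation of 2 can occur only there, so the regiochemistry that direct phenol prenylation cannot give is settled by the directing groups.

**27 ⇒ 24.** The ynol silyl ether is cut at C–O and O–Si to acetylene 24, an oxygen-transfer reagent and a silyl triflate. The bulky silyl group is chosen because it goes onto the ynolate oxygen and later leaves with fluoride.

## Roads not taken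

**Alternative 1:** The cut is the bond between the carboxyl-bearing furan carbon and the benzo ring, with the lactone kept closed. In the forward direction 7-(methoxymethoxy)-4-[3-(methoxymethoxy)-2-prenylphenoxy]-6-prenylcoumarin A1 would undergo Pd(OAc)2-catalysed dehydrogenative coupling to 3,9-bis(methoxymethoxy)-2,10-diprenylcoumestan A2, and deprotection and lactone opening would finish. The merits are real: the route is shorter and more convergent than the chosen one, the lactone protects acid and 2'-oxygen at once, and only one ortho C–H is free, so the closure is unambiguous. The weak points are that divalent palladium with an oxidant at high temperature meets two prenyl groups (allylic C–H activation, alkene oxidation), that A1 needs a 6-prenyl-7-oxygenated coumarin, which brings back the C5'/C3' prenylation problem, and that acetal removal at the end exposes prenylated phenols to acid. The chosen plan is longer; it sets against this that the C5' prenyl is placed by construction and that the ring-forming step is neutral and metal-free.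

**Alternative 2:** The cuts are the two aryl–CH2 bonds. Bis(1,1-dimethylallyl) ether A3 would rearrange thermally at both ether groups (aromatic Claisen) to diprenyl diphenol A4. Its strength is that both prenyl groups arrive last, so the benzofuran core could be built with acid and oxidants, and for the C7 prenyl this is as good as or better than the chosen route, which must carry a prenylated resorcinol through an acid step. Its weakness is regiochemistry on the resorcinol ring, where the 4'-ether can deliver the allyl unit to C3' between the oxygens as well as to C5'; in addition, two tertiary allyl ethers must be made through propargyl ethers and semi-hydrogenation. The chosen plan answers the C5' question without relying on a migratory preference.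

**Alternative 3:** The cut is the C2=C3 bond. Aryl glyoxylate ester A5 would be coupled with low-valent titanium from TiCl3 and zinc, ketone carbon to ester carbonyl carbon, to give tris-silyl benzofuran A6. It is convergent (the two arenes are joined by an esterification), uses one kind of protecting group, and is of similar length. Against it, the aroyl half needs a 5-prenylated 2,4-dioxygenated benzoic acid, again an arene prenylation with a C3/C5 question, and an α-keto ester is prone to pinacol dimerisation and simple reduction before it attacks a hindered, electron-rich ester carbonyl. The chosen plan forms its ring by pericyclic steps that lose only N2.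

Key step: step 12

Remark: the target has no stereocentre; E descriptors refer to the side-chain alkene, and 7, 29 and 31 are formed as racemates or diastereomer mixtures of no consequence.

## Route

Step 1
Reactants: 1 resorcinol
Product: 2 1,3-bis(methoxymethoxy)benzene
Conditions: MOMCl, i-Pr2NEt, CH2Cl2, 0 °C → rt
Reagents that add atoms: chloromethyl methyl ether, COCCl
Why: O-Alkylation of both phenols to the acetal ethers; these serve twice as directing groups for ortho-lithiation.

Step 2
Reactants: 2 1,3-bis(methoxymethoxy)benzene; 3 prenyl bromide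
Product: 5 1,3-bis(methoxymethoxy)-2-(3-methylbut-2-en-1-yl)benzene, via aryllithium 4 (not isolated)
Conditions: n-BuLi, THF, 0 °C → rt; CuI (10 mol %), 3, −78 °C → rt
Reagents that add atoms: none
Why: Directed ortho-metalation at the carbon between the two acetal oxygens, then copper-catalysed allylic substitution at the primary carbon of the bromide, which gives the linear prenyl group.

Step 3
Reactants: 6 methyl (E)-3-methoxyprop-2-enoate
Product: 8 methyl (Z)-2-iodo-3-methoxyprop-2-enoate, via iodoacetate adduct 7 (not isolated)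
Conditions: N-iodosuccinimide, AcOH, CH2Cl2, rt; then Et3N, rt
Reagents that add atoms: N-iodosuccinimide, O=C1CCC(=O)N1I
Why: Iodoacetoxylation of the enol ether (iodine on the nucleophilic α-carbon) and amine-induced E1cB loss of acetic acid give the (Z)-α-iodo-β-methoxyacrylate, a standard β-methoxyacrylate building block.

Step 4
Reactants: 5 1,3-bis(methoxymethoxy)-2-(3-methylbut-2-en-1-yl)benzene; 8 methyl (Z)-2-iodo-3-methoxyprop-2-enoate
Product: 11 methyl (E)-2-[2,4-bis(methoxymethoxy)-3-(3-methylbut-2-en-1-yl)phenyl]-3-methoxyprop-2-enoate, via aryllithium 9 (not isolated), via arylzinc chloride 10 (not isolated)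
Conditions: n-BuLi, TMEDA, THF, −20 → 0 °C; ZnCl2, −78 °C → rt; 8, Pd(PPh3)4 (5 mol %), 50 °C
Reagents that add atoms: none
Why: A second directed ortho-lithiation at the ring C–H next to an acetal oxygen, transmetalation to zinc and Negishi coupling with retention of alkene geometry; the arylzinc tolerates the ester.

Step 5
Reactants: 11 methyl (E)-2-[2,4-bis(methoxymethoxy)-3-(3-methylbut-2-en-1-yl)phenyl]-3-methoxyprop-2-enoate
Product: 13 methyl 6-hydroxy-7-(3-methylbut-2-en-1-yl)-1-benzofuran-3-carboxylate, via dihydroxyaryl methoxyacrylate 12 (not isolated)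
Conditions: HCl (0.5 M), MeOH, 50 °C
Reagents that add atoms: none
Why: Acid methanolysis removes both acetals; the phenol ortho to the acrylate adds to the protonated enol ether (5-exo attack on the oxocarbenium carbon) and loss of methanol aromatises the furan, a known cyclisation of 2-(2-hydroxyaryl)-3-alkoxyacrylates. Any lactone formed by attack on the ester is reopened by methanol.

Step 6
Reactants: 13 methyl 6-hydroxy-7-(3-methylbut-2-en-1-yl)-1-benzofuran-3-carboxylate
Product: 14 methyl 7-(3-methylbut-2-en-1-yl)-6-[(triisopropylsilyl)oxy]-1-benzofuran-3-carboxylate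
Conditions: i-Pr3SiOTf, 2,6-lutidine, CH2Cl2, 0 °C
Reagents that add atoms: triisopropylsilyl trifluoromethanesulfonate, CC(C)[Si](OS(=O)(=O)C(F)(F)F)(C(C)C)C(C)C
Why: Silylation of the hindered phenol with a silyl triflate and a non-nucleophilic base; the bulky silyl ether withstands amide bases, olefination and photolysis and later leaves with fluoride together with the silyl group brought in by the alkyne.

Step 7
Reactants: 14 methyl 7-(3-methylbut-2-en-1-yl)-6-[(triisopropylsilyl)oxy]-1-benzofuran-3-carboxylate
Product: 16 methyl 2-formyl-7-(3-methylbut-2-en-1-yl)-6-[(triisopropylsilyl)oxy]-1-benzofuran-3-carboxylate, via 2-magnesiated benzofuran 15 (not isolated)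
Conditions: TMPMgCl·LiCl, THF, −40 °C; DMF, −40 °C → rt; aq. NH4Cl
Reagents that add atoms: N,N-dimethylformamide, CN(C)C=O
Why: Directed magnesiation of the C2–H between ring oxygen and ester with a hindered amide base that spares the methyl ester at low temperature, then formylation; no oxidant meets the prenyl alkene.

Step 8
Reactants: 17 dimethyl (2-oxopropyl)phosphonate; 3 prenyl bromide
Product: 19 dimethyl (6-methyl-2-oxohept-5-en-1-yl)phosphonate, via phosphonate dianion 18 (not isolated)
Conditions: LiN(i-Pr)2 (2.1 equiv), THF, −78 → 0 °C; 3, −78 → 0 °C; then 1 M HCl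
Reagents that add atoms: none
Why: γ-Alkylation of a β-ketophosphonate dianion: the more basic terminal carbanion attacks the primary carbon of the allylic bromide and leaves the phosphonate-stabilised carbon free for olefination.

Step 9
Reactants: 16 methyl 2-formyl-7-(3-methylbut-2-en-1-yl)-6-[(triisopropylsilyl)oxy]-1-benzofuran-3-carboxylate; 19 dimethyl (6-methyl-2-oxohept-5-en-1-yl)phosphonate
Product: 20 methyl 2-[(1E)-7-methyl-3-oxoocta-1,6-dien-1-yl]-7-(3-methylbut-2-en-1-yl)-6-[(triisopropylsilyl)oxy]-1-benzofuran-3-carboxylate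
Conditions: LiCl, i-Pr2NEt, MeCN, rt
Reagents that add atoms: none
Why: Horner–Wadsworth–Emmons olefination of a non-enolisable aldehyde under mild LiCl/amine conditions gives the E enone; without hydroxide the ester and the aryl silyl ether are untouched.

Step 10
Reactants: 20 methyl 2-[(1E)-7-methyl-3-oxoocta-1,6-dien-1-yl]-7-(3-methylbut-2-en-1-yl)-6-[(triisopropylsilyl)oxy]-1-benzofuran-3-carboxylate
Product: 23 methyl 2-[(1E)-4-diazo-7-methyl-3-oxoocta-1,6-dien-1-yl]-7-(3-methylbut-2-en-1-yl)-6-[(triisopropylsilyl)oxy]-1-benzofuran-3-carboxylate, via lithium enolate 21 (not isolated), via trifluoroacetyl ketone 22 (not isolated)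
Conditions: LiN(SiMe3)2, THF, −78 °C; CF3CO2CH2CF3; dilute HCl work-up; then 4-acetamidobenzenesulfonyl azide, Et3N, H2O, MeCN, rt
Reagents that add atoms: 4-acetamidobenzenesulfonyl azide, CC(=O)Nc1ccc(cc1)S(=O)(=O)N=[N+]=[N-]
Why: Detrifluoroacetylative diazo transfer: deprotonation is possible only at the α'-methylene, the enolate is C-acylated by the trifluoroacetate, and the activated diketone takes up the diazo group with loss of the trifluoroacetyl group as its sulfonamide. This is the standard entry to α-diazo enones that fail in direct Regitz transfer.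

Step 11
Reactants: 24 acetylene
Product: 27 (triisopropylsilyloxy)acetylene, via lithium acetylide 25 (not isolated), via lithium ethynolate 26 (not isolated)
Conditions: n-BuLi, THF, −78 °C; t-BuOOLi (from t-BuOOH and LiN(SiMe3)2), −78 → −10 °C; i-Pr3SiOTf, −78 → 0 °C
Reagents that add atoms: tert-butyl hydroperoxide, CC(C)(C)OO; triisopropylsilyl trifluoromethanesulfonate, CC(C)[Si](OS(=O)(=O)C(F)(F)F)(C(C)C)C(C)C
Why: Oxidation of a lithium acetylide by lithium tert-butyl peroxide gives the ynolate, which a bulky silyl triflate silylates on oxygen; this is the established route from terminal alkynes to siloxyalkynes, here applied to acetylene with the acetylide kept cold.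

Step 12
Reactants: 23 methyl 2-[(1E)-4-diazo-7-methyl-3-oxoocta-1,6-dien-1-yl]-7-(3-methylbut-2-en-1-yl)-6-[(triisopropylsilyl)oxy]-1-benzofuran-3-carboxylate; 27 (triisopropylsilyloxy)acetylene
Product: 32 methyl 2-{2-hydroxy-5-(3-methylbut-2-en-1-yl)-4-[(triisopropylsilyl)oxy]phenyl}-7-(3-methylbut-2-en-1-yl)-6-[(triisopropylsilyl)oxy]-1-benzofuran-3-carboxylate, via vinylketene 28 (not isolated), via vinylcyclobutenone 29 (not isolated), via dienylketene 30 (not isolated), via cyclohexadienone 31 (not isolated)
Conditions: hν (medium-pressure Hg lamp, Pyrex), 27 (2 equiv), ClCH2CH2Cl, rt; then 80 °C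
Reagents that add atoms: none
Why: Irradiation expels N2 from 23 and the alkenyl group migrates from the carbonyl carbon to the diazo carbon (Wolff rearrangement), forming C5'–C6' and giving vinylketene 28 with prenyl on the ketene α-carbon. The electron-rich alkyne 27 adds to the ketene C=C in a regioselective (2+2) cycloaddition, its nucleophilic CH terminus bonding to the ketene carbonyl carbon (C2'–C3') and its oxygen-bearing carbon to the α-carbon (C4'–C5'), to give cyclobutenone 29. Four-electron conrotatory opening of 29 between the carbonyl carbon and the quaternary carbon gives dienylketene 30; six-electron disrotatory electrocyclic closure between the ketene carbon and the benzofuran-bearing alkene carbon (C1'–C2') closes the six-membered ring as dienone 31, which tautomerises to phenol 32. The closest known reaction is the second-generation Danheiser benzannulation of α-diazo enones with siloxyalkynes. No stereocentre remains, since the sp3 carbons of 29 and 31 are lost on ring opening and tautomerisation. The cycloaddition must be regioselective, and the polarity of the ynol ether against the ketene secures this, so the former ketone carbon becomes the free C2' phenol and the alkyne carbon the silylated C4' oxygen. The E alkene of 23 is also needed, since it puts the alkene terminus within reach of the ketene carbon after ring opening, and Wolff migration must outrun a 1,2-hydrogen shift from the prenyl CH2. The isolated trisubstituted alkenes do not absorb through Pyrex and react with the ketene far more slowly than the ynol ether does.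

Step 13
Reactants: 32 methyl 2-{2-hydroxy-5-(3-methylbut-2-en-1-yl)-4-[(triisopropylsilyl)oxy]phenyl}-7-(3-methylbut-2-en-1-yl)-6-[(triisopropylsilyl)oxy]-1-benzofuran-3-carboxylate
Product: 33 methyl 2-[2,4-dihydroxy-5-(3-methylbut-2-en-1-yl)phenyl]-6-hydroxy-7-(3-methylbut-2-en-1-yl)-1-benzofuran-3-carboxylate
Conditions: Bu4NF, AcOH, THF, 0 °C
Reagents that add atoms: none
Why: Fluoride cleaves both aryl silyl ethers; the acetic acid buffer keeps the phenols protonated, so the 2'-phenol does not close onto the ester and the prenyl groups meet no strong acid.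

Step 14
Reactants: 33 methyl 2-[2,4-dihydroxy-5-(3-methylbut-2-en-1-yl)phenyl]-6-hydroxy-7-(3-methylbut-2-en-1-yl)-1-benzofuran-3-carboxylate
Product: 34 Erythribyssin F, 2-[2,4-dihydroxy-5-(3-methylbut-2-en-1-yl)phenyl]-6-hydroxy-7-(3-methylbut-2-en-1-yl)-1-benzofuran-3-carboxylic acid
Conditions: LiOH, THF/MeOH/H2O, 40 °C; then 1 M HCl to pH 3–4, 0 °C
Reagents that add atoms: lithium hydroxide, [Li+].[OH-]
Why: Saponification of the methyl ester, helped if necessary by transient closure of the 2'-phenoxide to the coumestan lactone, which hydroxide reopens; cold acidification only to pH 3–4 should prevent relactonisation and chroman formation.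

## Compound list

1 | resorcinol | Oc1cccc(O)c1 | starting material
2 | 1,3-bis(methoxymethoxy)benzene | COCOc1cccc(OCOC)c1 | intermediate
3 | prenyl bromide (1-bromo-3-methylbut-2-ene) | CC(C)=CCBr | starting material
4 | [2,6-bis(methoxymethoxy)phenyl]lithium | [Li]c1c(OCOC)cccc1OCOC | intermediate
5 | 1,3-bis(methoxymethoxy)-2-(3-methylbut-2-en-1-yl)benzene | COCOc1cccc(OCOC)c1CC=C(C)C | intermediate
6 | methyl (E)-3-methoxyprop-2-enoate | CO/C=C/C(=O)OC | starting material
7 | methyl 3-acetoxy-2-iodo-3-methoxypropanoate (diastereomer mixture) | COC(OC(C)=O)C(I)C(=O)OC | intermediate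
8 | methyl (Z)-2-iodo-3-methoxyprop-2-enoate | CO/C=C(\I)C(=O)OC | intermediate
9 | [2,4-bis(methoxymethoxy)-3-(3-methylbut-2-en-1-yl)phenyl]lithium | [Li]c1ccc(OCOC)c(CC=C(C)C)c1OCOC | intermediate
10 | chloro[2,4-bis(methoxymethoxy)-3-(3-methylbut-2-en-1-yl)phenyl]zinc | Cl[Zn]c1ccc(OCOC)c(CC=C(C)C)c1OCOC | intermediate
11 | methyl (E)-2-[2,4-bis(methoxymethoxy)-3-(3-methylbut-2-en-1-yl)phenyl]-3-methoxyprop-2-enoate | CO/C=C(\c1ccc(OCOC)c(CC=C(C)C)c1OCOC)C(=O)OC | intermediate
12 | methyl (E)-2-[2,4-dihydroxy-3-(3-methylbut-2-en-1-yl)phenyl]-3-methoxyprop-2-enoate | CO/C=C(\c1ccc(O)c(CC=C(C)C)c1O)C(=O)OC | intermediate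
13 | methyl 6-hydroxy-7-(3-methylbut-2-en-1-yl)-1-benzofuran-3-carboxylate | COC(=O)c1coc2c(CC=C(C)C)c(O)ccc12 | intermediate
14 | methyl 7-(3-methylbut-2-en-1-yl)-6-[(triisopropylsilyl)oxy]-1-benzofuran-3-carboxylate | COC(=O)c1coc2c(CC=C(C)C)c(O[Si](C(C)C)(C(C)C)C(C)C)ccc12 | intermediate
15 | chloro{3-(methoxycarbonyl)-7-(3-methylbut-2-en-1-yl)-6-[(triisopropylsilyl)oxy]-1-benzofuran-2-yl}magnesium | COC(=O)c1c([Mg]Cl)oc2c(CC=C(C)C)c(O[Si](C(C)C)(C(C)C)C(C)C)ccc12 | intermediate
16 | methyl 2-formyl-7-(3-methylbut-2-en-1-yl)-6-[(triisopropylsilyl)oxy]-1-benzofuran-3-carboxylate | COC(=O)c1c(C=O)oc2c(CC=C(C)C)c(O[Si](C(C)C)(C(C)C)C(C)C)ccc12 | intermediate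
17 | dimethyl (2-oxopropyl)phosphonate | COP(=O)(CC(C)=O)OC | starting material
18 | 1,3-dianion of dimethyl (2-oxopropyl)phosphonate, dilithium salt | [Li+].[Li+].[CH2-]C([O-])=CP(=O)(OC)OC | intermediate
19 | dimethyl (6-methyl-2-oxohept-5-en-1-yl)phosphonate | COP(=O)(CC(=O)CCC=C(C)C)OC | intermediate
20 | methyl 2-[(1E)-7-methyl-3-oxoocta-1,6-dien-1-yl]-7-(3-methylbut-2-en-1-yl)-6-[(triisopropylsilyl)oxy]-1-benzofuran-3-carboxylate | COC(=O)c1c(/C=C/C(=O)CCC=C(C)C)oc2c(CC=C(C)C)c(O[Si](C(C)C)(C(C)C)C(C)C)ccc12 | intermediate
21 | lithium enolate of 20 (enolised towards C4 of the side chain) | COC(=O)c1c(/C=C/C(O[Li])=CCC=C(C)C)oc2c(CC=C(C)C)c(O[Si](C(C)C)(C(C)C)C(C)C)ccc12 | intermediate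
22 | methyl 2-[(1E)-7-methyl-3-oxo-4-(trifluoroacetyl)octa-1,6-dien-1-yl]-7-(3-methylbut-2-en-1-yl)-6-[(triisopropylsilyl)oxy]-1-benzofuran-3-carboxylate | COC(=O)c1c(/C=C/C(=O)C(CC=C(C)C)C(=O)C(F)(F)F)oc2c(CC=C(C)C)c(O[Si](C(C)C)(C(C)C)C(C)C)ccc12 | intermediate
23 | methyl 2-[(1E)-4-diazo-7-methyl-3-oxoocta-1,6-dien-1-yl]-7-(3-methylbut-2-en-1-yl)-6-[(triisopropylsilyl)oxy]-1-benzofuran-3-carboxylate | COC(=O)c1c(/C=C/C(=O)C(=[N+]=[N-])CC=C(C)C)oc2c(CC=C(C)C)c(O[Si](C(C)C)(C(C)C)C(C)C)ccc12 | intermediate
24 | acetylene | C#C | starting material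
25 | lithium acetylide (ethynyllithium) | [Li]C#C | intermediate
26 | lithium ethynolate | [Li]OC#C | intermediate
27 | (triisopropylsilyloxy)acetylene | C#CO[Si](C(C)C)(C(C)C)C(C)C | intermediate
28 | methyl 2-[(1E)-6-methyl-3-(oxomethylidene)hepta-1,5-dien-1-yl]-7-(3-methylbut-2-en-1-yl)-6-[(triisopropylsilyl)oxy]-1-benzofuran-3-carboxylate (vinylketene) | COC(=O)c1c(/C=C/C(CC=C(C)C)=C=O)oc2c(CC=C(C)C)c(O[Si](C(C)C)(C(C)C)C(C)C)ccc12 | intermediate
29 | methyl 2-{(E)-2-[1-(3-methylbut-2-en-1-yl)-4-oxo-2-[(triisopropylsilyl)oxy]cyclobut-2-en-1-yl]ethenyl}-7-(3-methylbut-2-en-1-yl)-6-[(triisopropylsilyl)oxy]-1-benzofuran-3-carboxylate (racemic) | COC(=O)c1c(/C=C/C2(CC=C(C)C)C(=O)C=C2O[Si](C(C)C)(C(C)C)C(C)C)oc2c(CC=C(C)C)c(O[Si](C(C)C)(C(C)C)C(C)C)ccc12 | intermediate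
30 | methyl 2-[(1E,3E)-3-(3-methylbut-2-en-1-yl)-6-oxo-4-[(triisopropylsilyl)oxy]hexa-1,3,5-trien-1-yl]-7-(3-methylbut-2-en-1-yl)-6-[(triisopropylsilyl)oxy]-1-benzofuran-3-carboxylate (dienylketene, ketenyl and alkenyl groups cis) | O=C=C/C(O[Si](C(C)C)(C(C)C)C(C)C)=C(CC=C(C)C)\C=C\c1oc2c(CC=C(C)C)c(O[Si](C(C)C)(C(C)C)C(C)C)ccc2c1C(=O)OC | intermediate
31 | methyl 2-{3-(3-methylbut-2-en-1-yl)-6-oxo-4-[(triisopropylsilyl)oxy]cyclohexa-2,4-dien-1-yl}-7-(3-methylbut-2-en-1-yl)-6-[(triisopropylsilyl)oxy]-1-benzofuran-3-carboxylate (racemic) | COC(=O)c1c(C2C=C(CC=C(C)C)C(O[Si](C(C)C)(C(C)C)C(C)C)=CC2=O)oc2c(CC=C(C)C)c(O[Si](C(C)C)(C(C)C)C(C)C)ccc12 | intermediate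
32 | methyl 2-{2-hydroxy-5-(3-methylbut-2-en-1-yl)-4-[(triisopropylsilyl)oxy]phenyl}-7-(3-methylbut-2-en-1-yl)-6-[(triisopropylsilyl)oxy]-1-benzofuran-3-carboxylate | COC(=O)c1c(-c2cc(CC=C(C)C)c(O[Si](C(C)C)(C(C)C)C(C)C)cc2O)oc2c(CC=C(C)C)c(O[Si](C(C)C)(C(C)C)C(C)C)ccc12 | intermediate
33 | methyl 2-[2,4-dihydroxy-5-(3-methylbut-2-en-1-yl)phenyl]-6-hydroxy-7-(3-methylbut-2-en-1-yl)-1-benzofuran-3-carboxylate | COC(=O)c1c(-c2cc(CC=C(C)C)c(O)cc2O)oc2c(CC=C(C)C)c(O)ccc12 | intermediate
34 | Erythribyssin F | CC(C)=CCc1cc(-c2oc3c(CC=C(C)C)c(O)ccc3c2C(=O)O)c(O)cc1O | target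

## Step count and least certain steps

Total: 14 steps. Longest linear sequence: 11 steps (1, 2, 4, 5, 6, 7, 9, 10, 12, 13, 14, from resorcinol); steps 3, 8 and 11 are side branches.

**Step 12 (key step).** Three processes may defeat it. A 1,2-hydrogen shift from the prenyl CH2 to the carbene carbon can compete with Wolff migration, because an acyclic α-alkyl diazo ketone populates the conformer that does not rearrange in concert. The benzofuranyl enone chromophore can filter the light and undergo E/Z isomerisation. The free phenol of the product can be acylated by vinylketene still present.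
Fallback: biaryl coupling in place of ring construction, setting out from 2 and 15 and returning at 33. Compound 2 is brominated twice with N-bromosuccinimide to 1,5-dibromo-2,4-bis(methoxymethoxy)benzene F1. One bromine–lithium exchange with n-BuLi and copper-catalysed alkylation with 3 give 1-bromo-2,4-bis(methoxymethoxy)-5-(3-methylbut-2-en-1-yl)benzene F2. Magnesium compound 15 is transmetalated with ZnCl2 and coupled with F2 (Pd2(dba)3 and a biaryl dialkylphosphine, Negishi coupling) to methyl 2-[2,4-bis(methoxymethoxy)-5-(3-methylbut-2-en-1-yl)phenyl]-7-(3-methylbut-2-en-1-yl)-6-[(triisopropylsilyl)oxy]-1-benzofuran-3-carboxylate F3. Bu4NF and then dilute HCl in MeOH give 33. The prenyl position is still fixed, by the site of halogen–metal exchange.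

**Step 11.** Monolithium acetylide may disproportionate to Li2C2 before it is oxidised, the ynolate may be silylated on carbon to a silylketene, and the volatile product may be lost on isolation.
Fallback: a fluoride-labile alkyl ynol ether made by the dichlorovinyl ether route, setting out from 23 and returning at 33. 2-(Trimethylsilyl)ethanol, KH and trichloroethylene give (E)-1,2-dichlorovinyl 2-(trimethylsilyl)ethyl ether F4. n-BuLi (2 equiv) and then methanol give [2-(trimethylsilyl)ethoxy]acetylene F5. F5 and 23 under the conditions of step 12 give methyl 2-{2-hydroxy-5-(3-methylbut-2-en-1-yl)-4-[2-(trimethylsilyl)ethoxy]phenyl}-7-(3-methylbut-2-en-1-yl)-6-[(triisopropylsilyl)oxy]-1-benzofuran-3-carboxylate F6. Excess Bu4NF with warming removes the silyl ether and the 2-(trimethylsilyl)ethyl ether and gives 33.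

**Step 10.** The amide base or the enolate may add in conjugate fashion to the doubly activated enone, trifluoroacetylation of the hindered methylene may be incomplete, and the sulfonyl azide may add to the electron-poor alkene.
Fallback: install the diazo group before the enone, setting out from 3 and 16 and returning at 23. Acetylacetone is C-alkylated with 3 (K2CO3, acetone) to 3-(3-methylbut-2-en-1-yl)pentane-2,4-dione F7. Deacylative diazo transfer (4-acetamidobenzenesulfonyl azide, DBU) gives 3-diazo-6-methylhept-5-en-2-one F8, whose only enolisable position is the methyl group. Its lithium enolate (LiN(SiMe3)2, −78 °C) adds to 16 to give aldol methyl 2-(4-diazo-1-hydroxy-7-methyl-3-oxooct-6-en-1-yl)-7-(3-methylbut-2-en-1-yl)-6-[(triisopropylsilyl)oxy]-1-benzofuran-3-carboxylate F9. Mesylation and elimination (MeSO2Cl, Et3N) give 23.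

**Step 5.** During acetal cleavage the prenyl group, flanked by two free phenols, may cyclise to a chroman or add methanol or HCl.
Fallback: fluoride-labile directing groups, setting out from 1 and returning at 12. Compound 1 and 2-(trimethylsilyl)ethoxymethyl chloride give 1,3-bis{[2-(trimethylsilyl)ethoxy]methoxy}benzene F10. The conditions of step 2 give its 2-(3-methylbut-2-en-1-yl) derivative F11, and those of step 4 give methyl (E)-2-[2,4-bis{[2-(trimethylsilyl)ethoxy]methoxy}-3-(3-methylbut-2-en-1-yl)phenyl]-3-methoxyprop-2-enoate F12. Bu4NF in THF at 60 °C frees 12, which is closed to 13 with pyridinium p-toluenesulfonate in MeOH, a much weaker acid than in step 5.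

**Step 4.** n-BuLi may deprotonate the benzylic and allylic CH2 of 5 (flanked by two directing groups) instead of the ring.
Fallback: fix the metalation site by halogen–lithium exchange, setting out from 2 and returning at 9. N-Bromosuccinimide (1 equiv) converts 2 to 1-bromo-2,4-bis(methoxymethoxy)benzene F13. LiN(i-Pr)2 deprotonates it between the two acetal oxygens, and copper-catalysed alkylation with 3 gives 1-bromo-2,4-bis(methoxymethoxy)-3-(3-methylbut-2-en-1-yl)benzene F14. t-BuLi at −78 °C then gives 9, which continues as in step 4.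

## Further compounds

F1 | step 12 | 1,5-dibromo-2,4-bis(methoxymethoxy)benzene | COCOc1cc(OCOC)c(Br)cc1Br
F2 | step 12 | 1-bromo-2,4-bis(methoxymethoxy)-5-(3-methylbut-2-en-1-yl)benzene | COCOc1cc(OCOC)c(CC=C(C)C)cc1Br
F3 | step 12 | methyl 2-[2,4-bis(methoxymethoxy)-5-(3-methylbut-2-en-1-yl)phenyl]-7-(3-methylbut-2-en-1-yl)-6-[(triisopropylsilyl)oxy]-1-benzofuran-3-carboxylate | COC(=O)c1c(-c2cc(CC=C(C)C)c(OCOC)cc2OCOC)oc2c(CC=C(C)C)c(O[Si](C(C)C)(C(C)C)C(C)C)ccc12
F4 | step 11 | (E)-1,2-dichlorovinyl 2-(trimethylsilyl)ethyl ether | Cl/C=C(/Cl)OCC[Si](C)(C)C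
F5 | step 11 | [2-(trimethylsilyl)ethoxy]acetylene | C#COCC[Si](C)(C)C
F6 | step 11 | methyl 2-{2-hydroxy-5-(3-methylbut-2-en-1-yl)-4-[2-(trimethylsilyl)ethoxy]phenyl}-7-(3-methylbut-2-en-1-yl)-6-[(triisopropylsilyl)oxy]-1-benzofuran-3-carboxylate | COC(=O)c1c(-c2cc(CC=C(C)C)c(OCC[Si](C)(C)C)cc2O)oc2c(CC=C(C)C)c(O[Si](C(C)C)(C(C)C)C(C)C)ccc12
F7 | step 10 | 3-(3-methylbut-2-en-1-yl)pentane-2,4-dione | CC(=O)C(CC=C(C)C)C(C)=O
F8 | step 10 | 3-diazo-6-methylhept-5-en-2-one | CC(=O)C(=[N+]=[N-])CC=C(C)C
F9 | step 10 | methyl 2-(4-diazo-1-hydroxy-7-methyl-3-oxooct-6-en-1-yl)-7-(3-methylbut-2-en-1-yl)-6-[(triisopropylsilyl)oxy]-1-benzofuran-3-carboxylate (racemic) | COC(=O)c1c(C(O)CC(=O)C(=[N+]=[N-])CC=C(C)C)oc2c(CC=C(C)C)c(O[Si](C(C)C)(C(C)C)C(C)C)ccc12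
F10 | step 5 | 1,3-bis{[2-(trimethylsilyl)ethoxy]methoxy}benzene | C[Si](C)(C)CCOCOc1cccc(OCOCC[Si](C)(C)C)c1
F11 | step 5 | 2-(3-methylbut-2-en-1-yl)-1,3-bis{[2-(trimethylsilyl)ethoxy]methoxy}benzene | C[Si](C)(C)CCOCOc1cccc(OCOCC[Si](C)(C)C)c1CC=C(C)C
F12 | step 5 | methyl (E)-2-[2,4-bis{[2-(trimethylsilyl)ethoxy]methoxy}-3-(3-methylbut-2-en-1-yl)phenyl]-3-methoxyprop-2-enoate | CO/C=C(\c1ccc(OCOCC[Si](C)(C)C)c(CC=C(C)C)c1OCOCC[Si](C)(C)C)C(=O)OC
F13 | step 4 | 1-bromo-2,4-bis(methoxymethoxy)benzene | COCOc1ccc(Br)c(OCOC)c1
F14 | step 4 | 1-bromo-2,4-bis(methoxymethoxy)-3-(3-methylbut-2-en-1-yl)benzene | COCOc1ccc(Br)c(OCOC)c1CC=C(C)C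
A1 | alternative 1 | 7-(methoxymethoxy)-4-[3-(methoxymethoxy)-2-(3-methylbut-2-en-1-yl)phenoxy]-6-(3-methylbut-2-en-1-yl)-2H-chromen-2-one | O=C1C=C(Oc2cccc(OCOC)c2CC=C(C)C)c2cc(CC=C(C)C)c(OCOC)cc2O1
A2 | alternative 1 | 3,9-bis(methoxymethoxy)-2,10-bis(3-methylbut-2-en-1-yl)coumestan | O=C1Oc2cc(OCOC)c(CC=C(C)C)cc2-c2oc3c(CC=C(C)C)c(OCOC)ccc3c21
A3 | alternative 2 | methyl 6-[(2-methylbut-3-en-2-yl)oxy]-2-{4-[(2-methylbut-3-en-2-yl)oxy]-2-[(triisopropylsilyl)oxy]phenyl}-1-benzofuran-3-carboxylate | COC(=O)c1c(-c2ccc(OC(C)(C)C=C)cc2O[Si](C(C)C)(C(C)C)C(C)C)oc2cc(OC(C)(C)C=C)ccc12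
A4 | alternative 2 | methyl 6-hydroxy-2-{4-hydroxy-5-(3-methylbut-2-en-1-yl)-2-[(triisopropylsilyl)oxy]phenyl}-7-(3-methylbut-2-en-1-yl)-1-benzofuran-3-carboxylate | COC(=O)c1c(-c2cc(CC=C(C)C)c(O)cc2O[Si](C(C)C)(C(C)C)C(C)C)oc2c(CC=C(C)C)c(O)ccc12
A5 | alternative 3 | methyl 2-[2-({2,4-bis[(tert-butyldimethylsilyl)oxy]-5-(3-methylbut-2-en-1-yl)benzoyl}oxy)-4-[(tert-butyldimethylsilyl)oxy]-3-(3-methylbut-2-en-1-yl)phenyl]-2-oxoacetate | COC(=O)C(=O)c1ccc(O[Si](C)(C)C(C)(C)C)c(CC=C(C)C)c1OC(=O)c1cc(CC=C(C)C)c(O[Si](C)(C)C(C)(C)C)cc1O[Si](C)(C)C(C)(C)C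
A6 | alternative 3 | methyl 2-{2,4-bis[(tert-butyldimethylsilyl)oxy]-5-(3-methylbut-2-en-1-yl)phenyl}-6-[(tert-butyldimethylsilyl)oxy]-7-(3-methylbut-2-en-1-yl)-1-benzofuran-3-carboxylate | COC(=O)c1c(-c2cc(CC=C(C)C)c(O[Si](C)(C)C(C)(C)C)cc2O[Si](C)(C)C(C)(C)C)oc2c(CC=C(C)C)c(O[Si](C)(C)C(C)(C)C)ccc12
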